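The four flasks are neighbours: larch, elm, maple and cedar share one charge and differ in the vessel, so what you work out on elm, the closed flask, you can carry to the others.

    starting material + free catalyst → free catalyst + open intermediate (k1 = 751 /M/min)
    reagent + catalyst intermediate → second catalyst + product (k2 = 1590 /M/min)
    second catalyst + open intermediate ⇌ catalyst intermediate (K3 = 49 /M, k3 = 170 /M/min)
    second catalyst + impurity → spent catalyst (k4 = 16000 /M/min)

in all of them: reagent 1.20 equiv; free catalyst 0.11 mol%; second catalyst 1 mol%; impurity 1.0 mM
- larch: starting material 0.15 M; one stirred flow tank at steady state, fed with the mixture as stated, mean residence time 50.0 min
- elm: starting material 0.15 M; everything together in a closed stirred flask, run for 5.0 min; time 5.0 min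
- maple: starting material 0.15 M; a single well-mixed tank run continuously and read at steady state, 5.0 min in it on average
- cedar: starting material 0.15 M (fed, over 5.00 min); all but starting material at the start; starting material goes in evenly over 5.00 min, the run ends at 5.0 min; time 5.0 min

- the stated concentrations are those of everything mixed, before any reaction; amounts are the same in each set-up
- the feed brings no volume worth counting
- run time (elm): 5.0 min

- the set-up with the highest amount of open intermediate at the outlet or at the end, in percent of the starting material put in ("none" if the first two lie within 2 percentage points) (larch / elm / maple / cedar / none)
- amount of open intermediate at the outlet or at the end, in percent of the starting material put in, larch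
- amount of open intermediate at the outlet or at the end, in percent of the starting material put in, elm
- amount of open intermediate at the outlet or at the end, in percent of the starting material put in, maple
- amount of open intermediate at the outlet or at the end, in percent of the starting material put in, cedar

Open intermediate is made from starting material by free catalyst, whose amount does not change, so its making life is 8.07 min. Second catalyst removes it. Taken as charged, c(second catalyst) is 1.50 mM, which gives a life of 3.92 min, and elm ends near 24.5%.

But the impurity objects. Second catalyst is in excess over the impurity, and the impurity falls fast: even at the tail, meeting the surviving second catalyst, its life is 0.125 min, far shorter than the making life. So I reckon that the impurity spends 1.0 mM of second catalyst almost at once and leaves 0.500 mM. The number to carry is therefore the loss life, the mean time open intermediate lasts against the second catalyst that survives the impurity: 11.8 min.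

A second doubt is that catalyst intermediate might hold second catalyst back. Yet with reagent as charged it lives 0.00349 min, shorter than the wait of 0.0392 min for second catalyst to meet open intermediate, even with the whole charge counted as open intermediate. Second catalyst stays the resting state, and the making and the loss of open intermediate each go as pseudo-first-order.

Two lives in series then give elm 36.8%. Cedar's even dose averages that curve over the ages of its molecules, which gives 22.1%. Taking the same loss life in the tank, maple gives 26.8%. So I commit to elm.

The forecast names elm, with 17.2% for larch, 37.1% for elm, 26.8% for maple and 22.1% for cedar, a shade above my elm, starting from "the impurity rapidly kills 1.0 of the 1.5 mM second catalyst". The simulation gives elm, with 17.2% for larch, 37.1% for elm, 26.8% for maple and 22.1% for cedar.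

Elm ends after 0.425 of a loss life, while larch holds its contents for 4.24 of them on average. Elm stands at 37.1% in part because its run is short and the step from second catalyst + impurity takes second catalyst away, the two acting together: run to 50.0 min, elm reads 4.79%, and with that step struck out it reads 24.9%. In larch, 11.8 min against the stay of 50.0 min reckons 16.4%, and the run gives 17.2%.

The constants used here were chosen freely; the result is computed.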